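**Assumption:** squamatic acid has no stereocentre (the SMILES carries no stereodescriptor), so the compound as drawn is the only stereoisomer and no stereocontrol is needed; acids 1 and 5 are taken as catalogue compounds.

## Retrosynthetic overview

1. Squamatic acid ⇐ its dibenzyl ester, by hydrogenolysis of both benzyl esters in the last step.
2. Key disconnection: the ring A aryl–C(=O) bond of the depside ester, not the ester C–O bond. The ring A aryl iodide (electrophilic carbon) is joined to an aryloxycarbonyl anion synthon (ArO–C(=O)⁻, acyl-anion type, d1), realised as CO plus the ring B phenol under palladium catalysis.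
3. Ring A iodide ⇐ 2,6-dihydroxy-4-methylbenzoic acid, by benzyl ester formation, mono-O-methylation and iodination ortho to the remaining OH.
4. Ring B phenol ⇐ 2,4-dihydroxy-3,6-dimethylbenzoic acid, by benzyl ester formation.
5. No ring is constructed: both benzene rings are bought. Ring A is elaborated first, ring B is protected, then the two are joined.

## Route

Step 1
Reactants: 1 2,6-dihydroxy-4-methylbenzoic acid
Product: 3 benzyl 2-hydroxy-6-methoxy-4-methylbenzoate, via benzyl 2,6-dihydroxy-4-methylbenzoate 2 (not isolated)
Conditions: BnBr (1.0 equiv), KHCO3 (1.2 equiv), DMF, 25 → 40 °C; then K2CO3 (1.5 equiv), MeI (1.1 equiv), 25 °C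
Reagents that add atoms: benzyl bromide BrCc1ccccc1; iodomethane CI
Why: Carboxylate-selective SN2 benzylation (KHCO3 deprotonates only the acid) followed in the same pot by Williamson mono-O-methylation, which stops after one methyl because the remaining OH is locked in a hydrogen bond to the ester carbonyl.

Step 2
Reactants: 3 benzyl 2-hydroxy-6-methoxy-4-methylbenzoate
Product: 4 benzyl 2-hydroxy-3-iodo-6-methoxy-4-methylbenzoate
Conditions: BnMe3N+ ICl2− (1.05 equiv), NaHCO3 (2 equiv), CH2Cl2–MeOH (5:2), 25 °C
Reagents that add atoms: benzyltrimethylammonium dichloroiodate C[N+](C)(C)Cc1ccccc1.Cl[I-]Cl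
Why: Electrophilic aromatic iodination goes to C3, which is ortho to the hydrogen-bonded OH and para to OMe, whereas C5 is squeezed between the ring methyl and the OMe group whose methyl turns toward it; the dichloroiodate/hydrogen carbonate system is known to iodinate chelated phenols ortho to the OH.

Step 3
Reactants: 5 2,4-dihydroxy-3,6-dimethylbenzoic acid
Product: 6 benzyl 2,4-dihydroxy-3,6-dimethylbenzoate
Conditions: BnBr (1.0 equiv), KHCO3 (1.2 equiv), DMF, 25 → 40 °C
Reagents that add atoms: benzyl bromide BrCc1ccccc1
Why: Carboxylate-selective SN2 benzylation; KHCO3 does not deprotonate the phenols, so both OH groups stay free.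

Step 4
Reactants: 4 benzyl 2-hydroxy-3-iodo-6-methoxy-4-methylbenzoate; 6 benzyl 2,4-dihydroxy-3,6-dimethylbenzoate (1.2 equiv)
Product: 7 dibenzyl squamatate (3-benzyl 1-[4-(benzyloxycarbonyl)-3-hydroxy-2,5-dimethylphenyl] 2-hydroxy-4-methoxy-6-methylbenzene-1,3-dicarboxylate)
Conditions: Pd(OAc)2 (5 mol %), Xantphos (7.5 mol %), CO (1 atm), Et3N (3 equiv), DMAP (20 mol %), toluene, 90 °C
Reagents that add atoms: carbon monoxide [C-]#[O+]
Why: Palladium-catalysed aryloxycarbonylation (Heck-type carbonylation): zerovalent palladium inserts into the C–I bond of 4, CO inserts to give an aroylpalladium species, and the free, non-chelated 4-OH of 6 captures it (the chelated 2-OH of 6 and the chelated, doubly flanked OH of 4 do not compete); in polarity terms the electrophilic ipso carbon of the aryl iodide is joined to a carbonyl carbon that is normally also an electrophile, with CO plus the phenol standing in for an aryloxycarbonyl anion (acyl-anion-type d1 synthon).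

Step 5
Reactants: 7 dibenzyl squamatate
Product: 8 squamatic acid (3-[(4-carboxy-3-hydroxy-2,5-dimethylphenoxy)carbonyl]-2-hydroxy-6-methoxy-4-methylbenzoic acid)
Conditions: H2 (1 atm), 10% Pd/C, EtOAc, 25 °C
Reagents that add atoms: none
Why: Hydrogenolysis of the two benzyl esters over palladium; the aryl ester (depside) link, the aryl methyl ether and the phenols are inert to H2 with Pd/C at room temperature.

## Compound list

1 | 2,6-dihydroxy-4-methylbenzoic acid | Cc1cc(O)c(C(=O)O)c(O)c1 | starting material
2 | benzyl 2,6-dihydroxy-4-methylbenzoate | Cc1cc(O)c(C(=O)OCc2ccccc2)c(O)c1 | intermediate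
3 | benzyl 2-hydroxy-6-methoxy-4-methylbenzoate | COc1cc(C)cc(O)c1C(=O)OCc1ccccc1 | intermediate
4 | benzyl 2-hydroxy-3-iodo-6-methoxy-4-methylbenzoate | COc1cc(C)c(I)c(O)c1C(=O)OCc1ccccc1 | intermediate
5 | 2,4-dihydroxy-3,6-dimethylbenzoic acid | Cc1cc(O)c(C)c(O)c1C(=O)O | starting material
6 | benzyl 2,4-dihydroxy-3,6-dimethylbenzoate | Cc1cc(O)c(C)c(O)c1C(=O)OCc1ccccc1 | intermediate
7 | dibenzyl squamatate (3-benzyl 1-[4-(benzyloxycarbonyl)-3-hydroxy-2,5-dimethylphenyl] 2-hydroxy-4-methoxy-6-methylbenzene-1,3-dicarboxylate) | COc1cc(C)c(C(=O)Oc2cc(C)c(C(=O)OCc3ccccc3)c(O)c2C)c(O)c1C(=O)OCc1ccccc1 | intermediate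
8 | squamatic acid | COc1cc(C)c(C(=O)Oc2cc(C)c(C(=O)O)c(O)c2C)c(O)c1C(=O)O | target

## Step count and risks

Total steps: 5. Longest linear sequence: 4 steps (1 → 3 → 4 → 7 → 8; steps 1, 2, 4, 5).

**Most likely to fail, first: step 4 (carbonylative depside union).** Both partners are hindered: the iodide is flanked on both sides, and the phenol is electron-poor with an ortho methyl. The free ortho-OH of 4 is a further unknown. The reaction class is established, but this substrate pair is untested. Fallback, setting out from 4 and coming back at 7: separate the C–C bond formation from the C–O bond formation. Hydroxycarbonylation of 4 (Pd(OAc)2, Xantphos, CO 1 atm, H2O, Et3N, dioxane, 80 °C) uses water as a small nucleophile and gives 3-(benzyloxycarbonyl)-2-hydroxy-4-methoxy-6-methylbenzoic acid F1; the carbon–carbon bond is still made from the aryl iodide and CO. F1 is then treated with trifluoroacetic anhydride in toluene at 25 °C, which forms its mixed trifluoroacetic anhydride F2 (not isolated). F2 acylates the 4-OH of 6 in the classical depside esterification and gives 7.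

**Second: step 2 (site of iodination).** Attack at C5, para to the OH, could compete with the wanted attack at C3. Fallback, setting out from 3 and coming back at 7: remove the regiochemical question by symmetry. Exhaustive methylation of 3 (excess MeI, K2CO3, DMF, 60 °C) gives benzyl 2,6-dimethoxy-4-methylbenzoate F3, whose two open ring positions are equivalent. Iodination (N-iodosuccinimide, cat. CF3CO2H, MeCN, 25 °C) can then give only benzyl 3-iodo-2,6-dimethoxy-4-methylbenzoate F4. The same carbonylative union with 6 as in step 4 gives the 2-O-methyl ether of dibenzyl squamatate F5. BCl3 (1.1 equiv, CH2Cl2, −78 → −20 °C, aqueous work-up) then removes selectively the methyl ether lying between the two ester carbonyls, which is twisted out of plane and chelated from both sides, and gives 7. Any benzyl ester lost at this point does no harm, since step 5 removes both.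

**Third: step 1 (one-pot benzylation and mono-methylation).** Over-methylation or stray O-benzylation could lower the yield. Fallback, setting out from 1 and coming back at 3: tie the acid and one OH together so that only one OH can be methylated. Treating 1 with acetone, trifluoroacetic anhydride and CF3CO2H (0 → 25 °C) gives the acetonide 5-hydroxy-2,2,7-trimethyl-4H-1,3-benzodioxin-4-one F6. Its single OH is methylated (MeI, K2CO3, acetone, reflux) to 5-methoxy-2,2,7-trimethyl-4H-1,3-benzodioxin-4-one F7. Opening of the dioxinone with benzyl alcohol (3 equiv) and K2CO3 (0.2 equiv) in DMF at 60 °C expels acetone and gives 3 directly.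

## Further compounds

F1 | step 4 | 3-(benzyloxycarbonyl)-2-hydroxy-4-methoxy-6-methylbenzoic acid | COc1cc(C)c(C(=O)O)c(O)c1C(=O)OCc1ccccc1
F2 | step 4 | mixed anhydride of F1 with trifluoroacetic acid | COc1cc(C)c(C(=O)OC(=O)C(F)(F)F)c(O)c1C(=O)OCc1ccccc1
F3 | step 2 | benzyl 2,6-dimethoxy-4-methylbenzoate | COc1cc(C)cc(OC)c1C(=O)OCc1ccccc1
F4 | step 2 | benzyl 3-iodo-2,6-dimethoxy-4-methylbenzoate | COc1cc(C)c(I)c(OC)c1C(=O)OCc1ccccc1
F5 | step 2 | 3-benzyl 1-[4-(benzyloxycarbonyl)-3-hydroxy-2,5-dimethylphenyl] 2,4-dimethoxy-6-methylbenzene-1,3-dicarboxylate | COc1cc(C)c(C(=O)Oc2cc(C)c(C(=O)OCc3ccccc3)c(O)c2C)c(OC)c1C(=O)OCc1ccccc1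
F6 | step 1 | 5-hydroxy-2,2,7-trimethyl-4H-1,3-benzodioxin-4-one | Cc1cc(O)c2c(c1)OC(C)(C)OC2=O
F7 | step 1 | 5-methoxy-2,2,7-trimethyl-4H-1,3-benzodioxin-4-one | COc1cc(C)cc2OC(C)(C)OC(=O)c12
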